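## The problem

Target **17** is an unbranched C20 chain. Its only ring is the α,β-unsaturated δ-lactone (O1, C2–C6). The side chain on C6 carries hydroxyls at C2', C4' and C6' and ends in an unfunctionalised nonyl group (C7'–C15').

All four stereocentres (6S, 2'S, 4'R, 6'R) are oxygen-bearing, and each pair is insulated by a methylene group. The array is anti (C6/C2'), anti (C2'/C4'), syn (C4'/C6'). It can be controlled only by reagent, by 1,3-induction or by 1,5-induction; the nonyl tail offers no handle.

The lactone does not tolerate strong bases, aluminium hydrides or basic protic media. These cause conjugate addition, ring opening, or oxa-Michael addition of the C2' hydroxyl onto C4. Chain building next to the lactone must therefore be mild, and the triol must be unveiled near neutrality.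

The feature the plan exploits is the segment C4–C5–C6(O1)–C1'–C2'(O)–C3'–C4'. Ring carbon C6 and chain carbon C2' are 1,3-anti carbinols of the same sense. Each carries a CH2–C arm (C5–C4 in the ring, C3'–C4' in the chain), and C1' lies on a local twofold axis. These atoms are exactly those of C2-symmetric (4S,6S)-nona-1,8-diene-4,6-diol **4**, whose two hydroxyls and two allyl groups are homotopic.

The remaining centres are related to this core by relationships that substrate control can deliver: C6' is 1,5-anti to C2', and C4' is 1,3-syn to C6'.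

## Retrosynthesis

**17 ⇒ 16.** Only the C2'–O–PMB bond is cut. The PMB ether is kept to the end because it does three jobs: it marks one of two homotopic hydroxyls, it is the β-alkoxy group that 1,5-induction needs, and it leaves under neutral oxidation that the lactone tolerates.

**16 ⇒ 14.** The C4'–H bond is cut (ketone reduction). Letting C4' arrive as a carbonyl is what permits the aldol below, and the C6' hydroxyl of **14** directs a 1,3-syn reduction through boron chelate **15**. The forward step must reduce a ketone next to an enoate.

**14 ⇒ 11 + 12.** The C5'–C6' bond is cut. This removes half the carbons as decanal **12** and leaves methyl ketone **11**. A cut at C6'–C7' would instead need a separate enantiopure C6' fragment. The forward aldol, through boron enolate **13**, must set C6' anti to the C2' ether across five atoms.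

**11 ⇒ 10.** The C4' ketone is traced back to the terminal alkene of **10** (Tsuji–Wacker oxidation). The allyl group on C2' is thus a latent acetone enolate. The oxidation must ignore the conjugated ring alkene.

**10 ⇒ 9 ⇒ 7 + 8.** The ring is cut at C3=C4 (ring-closing metathesis) and at O1–C2 (acylation with acryloyl chloride **8**). The Z-enoate is guaranteed by the ring. Ring closure also tells the two allyl groups of **7** apart, since only one can reach the acrylate through a six-membered ring.

**7 ⇒ 6 ⇒ 4 + 5.** The two homotopic hydroxyls of **4** are differentiated through p-methoxybenzylidene acetal **6** (from acetal **5**). Either C–O bond of **6** opens reductively to the same mono-PMB ether **7**, so no statistical mixture arises.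

**4 ⇒ 1 + 2.** C5–C6 and C2'–C3' are cut at once. Propane-1,3-diol **1** and two molecules of allyl acetate **2** give **4** by a two-directional, catalyst-controlled allylation via mono-adduct **3**. Eight of the 20 target carbons, two stereocentres and both later handles come from one operation on a C3 commodity diol.

## Roads not taken

**Alternative 1:** Linear growth from the tail, the most obvious route. Decanal would be allylated asymmetrically to (R)-tridec-1-en-4-ol **A1**. Three further cycles of protection, alkene cleavage and allylation would follow, then acryloylation and ring-closing metathesis. Every C–C cut lies between a carbinol and its allylic methylene, and each of the four centres needs its own stoichiometric or catalytic chiral step. The sequence is fully linear and well beyond a dozen steps, and protecting groups accumulate. The chosen plan makes two centres in one catalytic step and derives the other two from them.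

**Alternative 2:** Three-component linchpin coupling. The cuts are C3'–C4' and C4'–C5'. A 2-silyl-1,3-dithiane anion would open epoxide **A3** (carrying C6 and C2'), undergo silyl migration, and then open (R)-2-nonyloxirane **A2**. The masked C4' ketone would be unveiled and reduced syn to the free C6' hydroxyl. This is convergent, but both epoxides must be made enantiopure separately, and **A3** already contains two stereocentres. Dithiane removal must also spare an alkene and a PMB ether. The stereochemical work is moved into the fragments rather than reduced.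

**Alternative 3:** Two-directional allylation about C4'. In the anti,syn triad C2'/C4'/C6', the middle carbon is not a stereocentre while the ends are alike. Silyl ether **A4** would be doubly allylated to **A5**, fixing C2' and C6' at once with C4' coming for free. After desilylation, equilibrating ketalisation to acetonide **A6** would select the syn pair and so decide which end is C6'. This is attractive stereochemically, but the two allyl termini then need unrelated work. One needs a six-carbon extension and saturation. The other needs oxidative cleavage, a separate reagent-controlled allylation for C6 (anti to C2'), acryloylation and ring closure. The alkenes also cannot be told apart without extra steps. The count rises to about thirteen. The chosen C2 element gives both allyl groups an immediate, different use.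

Key step: step 1

Assumption: the (S)-configured Cl,MeO-BIPHEP ligand is taken to give the (S,S)-diol, by analogy with aliphatic primary alcohols; if the sense proves opposite, the antipodal ligand is used with no other change.

## Route

**Step 1**
Reactants: 1 propane-1,3-diol; 2 allyl acetate
Product: 4 (4S,6S)-nona-1,8-diene-4,6-diol, via (S)-hex-5-ene-1,3-diol 3 (not isolated)
Conditions: [Ir(cod)Cl]2 (5 mol%), (S)-Cl,MeO-BIPHEP (10 mol%), 4-chloro-3-nitrobenzoic acid (20 mol%), Cs2CO3 (40 mol%), allyl acetate (excess), 1,4-dioxane, 90 °C, sealed tube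
Reagents that add atoms: allyl acetate, C=CCOC(C)=O
Why: Two-directional, redox-neutral carbonyl allylation by transfer hydrogenation: the cyclometallated π-allyl iridium C,O-benzoate formed from the Ir(I) source, the nitrobenzoic acid, the bisphosphine and 2 dehydrogenates a primary hydroxyl of 1 by β-hydride elimination, and the allyl–iridium species adds to the resulting aldehyde through a closed chair-like transition state, after which ionisation of a further molecule of 2 regenerates the allyl complex and acetic acid is the only by-product. The closest known reaction type is this same iridium-catalysed enantioselective double C–H allylation of 1,3-diols, propane-1,3-diol included, so the step is precedented on the very substrate class. No ring is closed. Both new stereocentres (the future C6 and C2') are set by the ligand, which selects the face of each transient aldehyde independently, so the 1,3-anti relationship follows from two catalyst-controlled additions of like sense and not from substrate induction. Mono-adduct 3 of the wrong hand is carried by the second allylation mainly into the separable meso diol, so the enantiomeric purity of 4 should be amplified (Horeau principle). The step needs dehydrogenation of primary over secondary hydroxyl, secured because the secondary homoallylic alcohols of 3 and 4 are dehydrogenated far more slowly; it also needs the β-hydroxy aldehydes to stay at trace concentration so that they do not dehydrate, secured because each aldehyde is formed and consumed at the same metal centre.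

**Step 2**
Reactants: 4 (4S,6S)-nona-1,8-diene-4,6-diol; 5 4-methoxybenzaldehyde dimethyl acetal
Product: 6 (4S,6S)-2-(4-methoxyphenyl)-4,6-di(prop-2-en-1-yl)-1,3-dioxane
Conditions: CSA (cat.), CH2Cl2, 4 Å MS, rt
Reagents that add atoms: 4-methoxybenzaldehyde dimethyl acetal, COc1ccc(cc1)C(OC)OC
Why: Acid-catalysed transacetalisation of a 1,3-diol; the acetal carbon is not a stereocentre because both ring oxygens sit on carbons of identical configuration, so one compound forms and no stereocentre is touched.

**Step 3**
Reactants: 6 (4S,6S)-2-(4-methoxyphenyl)-4,6-di(prop-2-en-1-yl)-1,3-dioxane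
Product: 7 (4S,6S)-6-[(4-methoxyphenyl)methoxy]nona-1,8-dien-4-ol
Conditions: DIBAL-H (3 equiv), CH2Cl2, −78 → 0 °C; Rochelle salt work-up
Reagents that add atoms: none
Why: Reductive opening of a p-methoxybenzylidene acetal (aluminium coordinates one ring oxygen, hydride goes to the benzylic oxocarbenium carbon); the two possible C–O cleavages are related by the twofold axis of the parent diol and give the same mono-PMB ether, so the homotopic hydroxyls are differentiated without a statistical mixture. Terminal alkenes are not hydroaluminated at this temperature.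

**Step 4**
Reactants: 7 (4S,6S)-6-[(4-methoxyphenyl)methoxy]nona-1,8-dien-4-ol; 8 acryloyl chloride
Product: 9 (4S,6S)-6-[(4-methoxyphenyl)methoxy]nona-1,8-dien-4-yl prop-2-enoate
Conditions: iPr2NEt, DMAP (cat.), CH2Cl2, −20 → 0 °C
Reagents that add atoms: acryloyl chloride, C=CC(=O)Cl
Why: DMAP-catalysed O-acylation of the only free hydroxyl (the future O1); low temperature and a hindered base keep the acrylate from polymerising or taking up nucleophiles.

**Step 5**
Reactants: 9 (4S,6S)-6-[(4-methoxyphenyl)methoxy]nona-1,8-dien-4-yl prop-2-enoate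
Product: 10 (6S)-6-[(2S)-2-[(4-methoxyphenyl)methoxy]pent-4-en-1-yl]-5,6-dihydro-2H-pyran-2-one
Conditions: Grubbs II (5 mol%), CH2Cl2 (5 mM), 40 °C
Reagents that add atoms: none
Why: Ring-closing metathesis of the acrylate onto the allyl group on the same carbinol forms C3=C4 in a six-membered ring (Z by necessity) and releases ethene; the other allyl group could reach the acrylate only through an eight-membered ring. The conjugated product does not re-enter the catalytic cycle, so it is the sink of the metathesis equilibria.

**Step 6**
Reactants: 10 (6S)-6-[(2S)-2-[(4-methoxyphenyl)methoxy]pent-4-en-1-yl]-5,6-dihydro-2H-pyran-2-one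
Product: 11 (6S)-6-[(2R)-2-[(4-methoxyphenyl)methoxy]-4-oxopentyl]-5,6-dihydro-2H-pyran-2-one
Conditions: PdCl2 (10 mol%), CuCl (1 equiv), O2 (1 atm), DMF/H2O 7:1, rt
Reagents that add atoms: water, O
Why: Tsuji–Wacker oxidation: Markovnikov hydroxypalladation of the terminal alkene and β-hydride elimination give the methyl ketone at C4', while the electron-poor, 1,2-disubstituted ring alkene is inert. The descriptor at C2' changes to R only because the priorities change.

**Step 7**
Reactants: 11 (6S)-6-[(2R)-2-[(4-methoxyphenyl)methoxy]-4-oxopentyl]-5,6-dihydro-2H-pyran-2-one; 12 decanal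
Product: 14 (6S)-6-[(2R,6R)-6-hydroxy-2-[(4-methoxyphenyl)methoxy]-4-oxopentadecyl]-5,6-dihydro-2H-pyran-2-one, via dicyclohexylboron enolate 13 (not isolated)
Conditions: c-Hex2BCl, Et3N, Et2O, −78 → 0 °C; then 12, −78 → −20 °C; MeOH/pH 7 buffer/H2O2, 0 °C
Reagents that add atoms: decanal, CCCCCCCCCC=O
Why: Boron aldol reaction of a methyl ketone under 1,5-anti induction: the kinetic boron enolate 13, formed on the methyl side, adds to decanal with the established preference of β-PMB-oxy methyl ketone boron enolates for the 1,5-anti adduct, so C6' forms anti to the C2' ether (6'R). The amine-buffered enolisation at low temperature should leave the lactone untouched.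

**Step 8**
Reactants: 14 (6S)-6-[(2R,6R)-6-hydroxy-2-[(4-methoxyphenyl)methoxy]-4-oxopentadecyl]-5,6-dihydro-2H-pyran-2-one
Product: 16 (6S)-6-[(2S,4R,6R)-4,6-dihydroxy-2-[(4-methoxyphenyl)methoxy]pentadecyl]-5,6-dihydro-2H-pyran-2-one, via diethylboron chelate 15 (not isolated)
Conditions: Et2BOMe, THF/MeOH 4:1, −78 °C; then NaBH4, −78 °C; AcOH; MeOH azeotrope
Reagents that add atoms: none
Why: Narasaka–Prasad reduction: Et2BOMe ties the C6' hydroxyl and the C4' ketone into six-membered chelate 15, and external hydride attacks the half-chair axially, giving the 4',6'-syn diol (4'R). At −78 °C borohydride should not touch the conjugated lactone, and the non-oxidative work-up avoids basic peroxide.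

**Step 9**
Reactants: 16 (6S)-6-[(2S,4R,6R)-4,6-dihydroxy-2-[(4-methoxyphenyl)methoxy]pentadecyl]-5,6-dihydro-2H-pyran-2-one
Product: 17 (6S)-6-[(2S,4R,6R)-2,4,6-trihydroxypentadecyl]-5,6-dihydro-2H-pyran-2-one
Conditions: DDQ, CH2Cl2/pH 7 buffer 10:1, 0 °C
Reagents that add atoms: none
Why: Oxidative cleavage of the PMB ether (hydride abstraction to the benzylic oxocarbenium ion, hydrolysis by the buffered water) under neutral conditions that neither open the lactone nor promote oxa-Michael addition; no stereocentre is touched.

## Compound list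

1 | propane-1,3-diol | OCCCO | starting material
2 | allyl acetate | C=CCOC(C)=O | starting material
3 | (S)-hex-5-ene-1,3-diol | C=CC[C@H](O)CCO | intermediate
4 | (4S,6S)-nona-1,8-diene-4,6-diol | C=CC[C@H](O)C[C@@H](O)CC=C | intermediate
5 | 4-methoxybenzaldehyde dimethyl acetal | COc1ccc(cc1)C(OC)OC | starting material
6 | (4S,6S)-2-(4-methoxyphenyl)-4,6-di(prop-2-en-1-yl)-1,3-dioxane | C=CC[C@H]1C[C@H](CC=C)OC(c2ccc(OC)cc2)O1 | intermediate
7 | (4S,6S)-6-[(4-methoxyphenyl)methoxy]nona-1,8-dien-4-ol | C=CC[C@H](OCc1ccc(OC)cc1)C[C@@H](O)CC=C | intermediate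
8 | acryloyl chloride | C=CC(=O)Cl | starting material
9 | (4S,6S)-6-[(4-methoxyphenyl)methoxy]nona-1,8-dien-4-yl prop-2-enoate | C=CC[C@H](OCc1ccc(OC)cc1)C[C@@H](OC(=O)C=C)CC=C | intermediate
10 | (6S)-6-[(2S)-2-[(4-methoxyphenyl)methoxy]pent-4-en-1-yl]-5,6-dihydro-2H-pyran-2-one | C=CC[C@H](OCc1ccc(OC)cc1)C[C@@H]1CC=CC(=O)O1 | intermediate
11 | (6S)-6-[(2R)-2-[(4-methoxyphenyl)methoxy]-4-oxopentyl]-5,6-dihydro-2H-pyran-2-one | CC(=O)C[C@H](OCc1ccc(OC)cc1)C[C@@H]1CC=CC(=O)O1 | intermediate
12 | decanal | CCCCCCCCCC=O | starting material
13 | (6S)-6-[(2R)-4-[(dicyclohexylboranyl)oxy]-2-[(4-methoxyphenyl)methoxy]pent-4-en-1-yl]-5,6-dihydro-2H-pyran-2-one (boron enolate) | C=C(OB(C1CCCCC1)C1CCCCC1)C[C@H](OCc1ccc(OC)cc1)C[C@@H]1CC=CC(=O)O1 | intermediate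
14 | (6S)-6-[(2R,6R)-6-hydroxy-2-[(4-methoxyphenyl)methoxy]-4-oxopentadecyl]-5,6-dihydro-2H-pyran-2-one | CCCCCCCCC[C@@H](O)CC(=O)C[C@H](OCc1ccc(OC)cc1)C[C@@H]1CC=CC(=O)O1 | intermediate
15 | (6S)-6-[(2R,6R)-6-[(diethylboranyl)oxy]-2-[(4-methoxyphenyl)methoxy]-4-oxopentadecyl]-5,6-dihydro-2H-pyran-2-one (boron chelate) | CCCCCCCCC[C@@H](OB(CC)CC)CC(=O)C[C@H](OCc1ccc(OC)cc1)C[C@@H]1CC=CC(=O)O1 | intermediate
16 | (6S)-6-[(2S,4R,6R)-4,6-dihydroxy-2-[(4-methoxyphenyl)methoxy]pentadecyl]-5,6-dihydro-2H-pyran-2-one | CCCCCCCCC[C@@H](O)C[C@@H](O)C[C@H](OCc1ccc(OC)cc1)C[C@@H]1CC=CC(=O)O1 | intermediate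
17 | (6S)-6-[(2S,4R,6R)-2,4,6-trihydroxypentadecyl]-5,6-dihydro-2H-pyran-2-one | CCCCCCCCC[C@@H](O)C[C@@H](O)C[C@H](O)C[C@@H]1CC=CC(=O)O1 | target

## Step count and risks

Total: 9 steps. Longest linear sequence: 9 steps (1 → 17).

**Step 1 (key step).** The second allylation may stall at the mono-adduct. Facial control may erode at 90 °C, which shows up as meso diol. The transient β-hydroxy aldehydes may dehydrate if they leave the catalyst.

Fallback (linear, reagent- and chelation-controlled, from 1 back to 7): monosilylation of 1 (NaH, TBSCl) gives 3-[(tert-butyldimethylsilyl)oxy]propan-1-ol F1. Oxidation (SO3·pyridine, DMSO, iPr2NEt) gives 3-[(tert-butyldimethylsilyl)oxy]propanal F2. Allylboration with (−)-B-allyldiisopinocampheylborane gives (3S)-1-[(tert-butyldimethylsilyl)oxy]hex-5-en-3-ol F3. PMB ether formation (PMB trichloroacetimidate, cat. PPTS) gives tert-butyl{[(3S)-3-[(4-methoxyphenyl)methoxy]hex-5-en-1-yl]oxy}dimethylsilane F4. TBAF gives (3S)-3-[(4-methoxyphenyl)methoxy]hex-5-en-1-ol F5, and oxidation gives (3S)-3-[(4-methoxyphenyl)methoxy]hex-5-enal F6. Chelation-controlled addition of allyltributylstannane (MgBr2·OEt2, CH2Cl2) then sets the 1,3-anti carbinol and rejoins the route at 7.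

**Step 5.** Both allyl termini load the catalyst faster than the acrylate. Closure of the two allyl groups onto each other (a seven-membered carbocycle) and intermolecular cross-metathesis therefore compete with lactone formation.

Fallback (no metathesis, from 7 back to 16): esterification of 7 with diethylphosphonoacetic acid (DCC, DMAP) gives (4S,6S)-6-[(4-methoxyphenyl)methoxy]nona-1,8-dien-4-yl (diethoxyphosphoryl)acetate F7. Cleavage of both alkenes (OsO4 cat., NaIO4, 2,6-lutidine; ozone is avoided because of the PMB arene) gives (3R,5R)-5-[(4-methoxyphenyl)methoxy]-1,7-dioxoheptan-3-yl (diethoxyphosphoryl)acetate F8. Intramolecular Horner–Wadsworth–Emmons olefination (LiCl, iPr2NEt, MeCN, high dilution) can reach only the nearer aldehyde through a six-membered ring and gives the lactone aldehyde F9. From F9 the sequence of the step 7 fallback (Mukaiyama aldol with F10 to F11, then syn reduction) returns to the route at 16.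

**Step 7.** 1,5-Induction may be weak for this particular β-substituent. The boron enolate or the amine may also attack the unsaturated lactone (conjugate addition, γ-deprotonation).

Fallback (other bond, other control element, from 10 back to 16): oxidative cleavage of the terminal alkene of 10 (OsO4 cat., NaIO4, 2,6-lutidine) gives (3R)-3-[(4-methoxyphenyl)methoxy]-4-[(2S)-6-oxo-3,6-dihydro-2H-pyran-2-yl]butanal F9. Mukaiyama aldol addition of trimethyl(undec-1-en-2-yloxy)silane F10 (from undecan-2-one, LDA, TMSCl) with BF3·OEt2 at −78 °C forms C4'–C5' under the 1,3-anti induction of β-alkoxy aldehydes. This gives (6S)-6-[(2S,4S)-4-hydroxy-2-[(4-methoxyphenyl)methoxy]-6-oxopentadecyl]-5,6-dihydro-2H-pyran-2-one F11. Its C6' ketone is reduced syn to the C4' hydroxyl (Et2BOMe, NaBH4), which gives 16.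

**Step 9.** The benzylic oxocarbenium ion may be captured by the neighbouring C4' hydroxyl (acetal formation) instead of by water, and the ring so formed may be over-oxidised.

Fallback (change of protecting-group order, from 16 back to 17): ketalisation of 16 (2,2-dimethoxypropane, PPTS) gives (6S)-6-[(2S)-3-[(4S,6R)-2,2-dimethyl-6-nonyl-1,3-dioxan-4-yl]-2-[(4-methoxyphenyl)methoxy]propyl]-5,6-dihydro-2H-pyran-2-one F12, in which no hydroxyl flanks the PMB ether. DDQ then gives (6S)-6-[(2S)-3-[(4S,6R)-2,2-dimethyl-6-nonyl-1,3-dioxan-4-yl]-2-hydroxypropyl]-5,6-dihydro-2H-pyran-2-one F13. Aqueous acetic acid removes the acetonide and gives 17.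

## Further compounds

F1 | step 1 | 3-[(tert-butyldimethylsilyl)oxy]propan-1-ol | OCCCO[Si](C)(C)C(C)(C)C
F2 | step 1 | 3-[(tert-butyldimethylsilyl)oxy]propanal | O=CCCO[Si](C)(C)C(C)(C)C
F3 | step 1 | (3S)-1-[(tert-butyldimethylsilyl)oxy]hex-5-en-3-ol | C=CC[C@H](O)CCO[Si](C)(C)C(C)(C)C
F4 | step 1 | tert-butyl{[(3S)-3-[(4-methoxyphenyl)methoxy]hex-5-en-1-yl]oxy}dimethylsilane | C=CC[C@H](OCc1ccc(OC)cc1)CCO[Si](C)(C)C(C)(C)C
F5 | step 1 | (3S)-3-[(4-methoxyphenyl)methoxy]hex-5-en-1-ol | C=CC[C@H](OCc1ccc(OC)cc1)CCO
F6 | step 1 | (3S)-3-[(4-methoxyphenyl)methoxy]hex-5-enal | C=CC[C@H](OCc1ccc(OC)cc1)CC=O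
F7 | step 5 | (4S,6S)-6-[(4-methoxyphenyl)methoxy]nona-1,8-dien-4-yl (diethoxyphosphoryl)acetate | C=CC[C@H](OCc1ccc(OC)cc1)C[C@@H](OC(=O)CP(=O)(OCC)OCC)CC=C
F8 | step 5 | (3R,5R)-5-[(4-methoxyphenyl)methoxy]-1,7-dioxoheptan-3-yl (diethoxyphosphoryl)acetate | O=CC[C@H](OCc1ccc(OC)cc1)C[C@@H](OC(=O)CP(=O)(OCC)OCC)CC=O
F9 | step 7 | (3R)-3-[(4-methoxyphenyl)methoxy]-4-[(2S)-6-oxo-3,6-dihydro-2H-pyran-2-yl]butanal | O=CC[C@H](OCc1ccc(OC)cc1)C[C@@H]1CC=CC(=O)O1
F10 | step 7 | trimethyl(undec-1-en-2-yloxy)silane | C=C(O[Si](C)(C)C)CCCCCCCCC
F11 | step 7 | (6S)-6-[(2S,4S)-4-hydroxy-2-[(4-methoxyphenyl)methoxy]-6-oxopentadecyl]-5,6-dihydro-2H-pyran-2-one | CCCCCCCCCC(=O)C[C@@H](O)C[C@H](OCc1ccc(OC)cc1)C[C@@H]1CC=CC(=O)O1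
F12 | step 9 | (6S)-6-[(2S)-3-[(4S,6R)-2,2-dimethyl-6-nonyl-1,3-dioxan-4-yl]-2-[(4-methoxyphenyl)methoxy]propyl]-5,6-dihydro-2H-pyran-2-one | CCCCCCCCC[C@@H]1C[C@H](C[C@H](OCc2ccc(OC)cc2)C[C@@H]2CC=CC(=O)O2)OC(C)(C)O1
F13 | step 9 | (6S)-6-[(2S)-3-[(4S,6R)-2,2-dimethyl-6-nonyl-1,3-dioxan-4-yl]-2-hydroxypropyl]-5,6-dihydro-2H-pyran-2-one | CCCCCCCCC[C@@H]1C[C@H](C[C@H](O)C[C@@H]2CC=CC(=O)O2)OC(C)(C)O1
A1 | alternative 1 | (R)-tridec-1-en-4-ol | CCCCCCCCC[C@@H](O)CC=C
A2 | alternative 2 | (R)-2-nonyloxirane | CCCCCCCCC[C@@H]1CO1
A3 | alternative 2 | (2R)-2-[(2S)-2-[(4-methoxyphenyl)methoxy]pent-4-en-1-yl]oxirane | C=CC[C@H](OCc1ccc(OC)cc1)C[C@@H]1CO1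
A4 | alternative 3 | 3-[(tert-butyldimethylsilyl)oxy]pentane-1,5-diol | OCCC(O[Si](C)(C)C(C)(C)C)CCO
A5 | alternative 3 | (4R,8R)-6-[(tert-butyldimethylsilyl)oxy]undeca-1,10-diene-4,8-diol | C=CC[C@@H](O)CC(O[Si](C)(C)C(C)(C)C)C[C@H](O)CC=C
A6 | alternative 3 | (2R)-1-[(4S,6R)-2,2-dimethyl-6-(prop-2-en-1-yl)-1,3-dioxan-4-yl]pent-4-en-2-ol | C=CC[C@@H]1C[C@H](C[C@H](O)CC=C)OC(C)(C)O1
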